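A direct plan would join the aryl bromide A1 and the phenol A2, both arylacetic esters, by an Ullmann etherification to the diester A3,
reduce A3 to the diol A4, oxidise A4 to the bis(arylacetaldehyde) A5, and close both imidazoles last by a twofold Debus–Radziszewski condensation.
Weakest would be that twofold imidazole synthesis: it would fall on the last material, on an enolisable, aldol-prone dialdehyde, with eight C–N bonds to form.
The reduction and re-oxidation of both arms would spend two steps on oxidation state alone and would end in that same unstable dialdehyde.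
The etherification would need an electron-rich, ortho-substituted aryl bromide as electrophile, beside two base-sensitive ester CH2 groups.

Plan of the new route
The retrosynthesis cuts the two C(sp2)–CH2 bonds first (at C2 of ring A, ortho to the ether oxygen, and at C3 of ring B), then the O–C1 bond of ring B.
Enabling feature: each imidazole is bound through C2, the amidine carbon between N1 and N3, to a CH2 on a benzene sp2 carbon, and both arms are identical.
The CH3 of 2-methylimidazole is therefore an acidic 2-azaallyl position that already holds a whole arm, and one nucleophile serves twice.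
All four rings enter intact: rings A and B are joined through oxygen at room temperature with ring A as the phenol nucleophile; the imidazole rings C and D are then attached together in one three-component Negishi coupling.
No imidazole is built, so no arylacetaldehyde, no redox correction and no late ring synthesis arise, and the ether step needs no aryl halide electrophile.
Key step: step 3

Remark on the chemistry: the target has no stereocentre; each imidazole N–H is written as one of two rapidly interconverting tautomers; compounds 1, 2 and 4 are taken as commercial.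

Step 1
Reactants: 1 2-bromo-4-methoxyphenol; 2 (3-bromophenyl)boronic acid
Product: 3 2-bromo-1-(3-bromophenoxy)-4-methoxybenzene
Conditions: 2 (2.0 equiv), Cu(OAc)2 (1.0 equiv), pyridine (5 equiv), 4 Å molecular sieves, CH2Cl2, air, rt
Reagents that add atoms: none
Why: In this Chan–Lam O-arylation the phenoxide of 1 and the aryl group of 2 meet on divalent copper and reductive elimination from a trivalent copper aryl phenoxide forms the C–O bond at room temperature, so the hindered, electron-rich ring A acts as the nucleophile and both C–Br bonds, inert to copper under these conditions, should survive for the key step.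

Step 2
Reactants: 4 2-methyl-1H-imidazole
Product: 5 2-methyl-1-trityl-1H-imidazole (2-methyl-1-(triphenylmethyl)imidazole)
Conditions: TrCl (1.05 equiv), Et3N (1.5 equiv), DMF, rt
Reagents that add atoms: trityl chloride (chlorotriphenylmethane), ClC(c1ccccc1)(c1ccccc1)c1ccccc1
Why: N-Tritylation of the imidazole (SN1-type N-alkylation) can give only one product because the two ring nitrogens of 4 are equivalent by tautomerism, and the trityl group removes the acidic N–H and shields C5–H for the metalation to follow.

Step 3
Reactants: 3 2-bromo-1-(3-bromophenoxy)-4-methoxybenzene; 5 2-methyl-1-trityl-1H-imidazole (two molecules are incorporated per molecule of 3)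
Product: 8 2-[[5-methoxy-2-[3-[(1-tritylimidazol-2-yl)methyl]phenoxy]phenyl]methyl]-1-tritylimidazole, via lithiomethylimidazole 6 (not isolated), via imidazolylmethylzinc chloride 7 (not isolated)
Conditions: 5 (3.0 equiv), n-BuLi (3.0 equiv), THF, −78 °C; ZnCl2 (3.2 equiv), −78 °C → rt; then 3 (1.0 equiv), Pd(OAc)2 (5 mol%), SPhos (2-dicyclohexylphosphino-2',6'-dimethoxybiphenyl, 10 mol%), THF, 60 °C
Reagents that add atoms: none
Why: n-BuLi removes a proton from the C2-methyl group of 5 to give the 2-azaallyl anion 6, delocalised onto N3, and ZnCl2 converts it into the zinc reagent 7. Zerovalent palladium, formed in the flask from Pd(OAc)2, SPhos and 7, inserts into a C–Br bond of 3, transmetalation with 7 and reductive elimination form the C(sp2)–CH2 bond, and the cycle runs a second time on the other ring. The closest known reaction type is the Negishi coupling of benzylic and 2-azaarylmethyl (picolyl-type) zinc halides with aryl bromides. No ring is closed and no stereocentre is formed. The step needs lateral rather than ring metalation of 5, which the acidity of the CH3 on the amidine carbon C2 and the trityl shield over C5–H should secure, and coupling at carbon rather than at N3, which is favoured because only C-arylation keeps the imidazole aromatic. It also needs both bromides to react, including the one ortho to the aryloxy group on the electron-rich ring A, for which the bulky, electron-rich biarylphosphine and the excess of 7 are chosen.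

Step 4
Reactants: 8 2-[[5-methoxy-2-[3-[(1-tritylimidazol-2-yl)methyl]phenoxy]phenyl]methyl]-1-tritylimidazole
Product: 9 Lepidine C, 2-[[2-[3-(1H-imidazol-2-ylmethyl)phenoxy]-5-methoxyphenyl]methyl]-1H-imidazole
Conditions: TFA, Et3SiH (4 equiv), CH2Cl2, rt; then aq. NaHCO3
Reagents that add atoms: none
Why: In this acidolytic N-detritylation, protonation of each imidazole lets the trityl cation leave and triethylsilane reduces it irreversibly to triphenylmethane, which should keep it from alkylating the electron-rich ring A, while the diaryl ether, the methyl ether and the benzylic CH2 groups are inert to TFA at room temperature.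

**Compound list**

1 | 2-bromo-4-methoxyphenol | COc1ccc(O)c(Br)c1 | starting material
2 | (3-bromophenyl)boronic acid | OB(O)c1cccc(Br)c1 | starting material
3 | 2-bromo-1-(3-bromophenoxy)-4-methoxybenzene | COc1ccc(Oc2cccc(Br)c2)c(Br)c1 | intermediate
4 | 2-methyl-1H-imidazole | Cc1ncc[nH]1 | starting material
5 | 2-methyl-1-trityl-1H-imidazole | Cc1nccn1C(c1ccccc1)(c1ccccc1)c1ccccc1 | intermediate
6 | [(1-tritylimidazol-2-yl)methyl]lithium | [Li]Cc1nccn1C(c1ccccc1)(c1ccccc1)c1ccccc1 | intermediate
7 | chloro[(1-tritylimidazol-2-yl)methyl]zinc | Cl[Zn]Cc1nccn1C(c1ccccc1)(c1ccccc1)c1ccccc1 | intermediate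
8 | 2-[[5-methoxy-2-[3-[(1-tritylimidazol-2-yl)methyl]phenoxy]phenyl]methyl]-1-tritylimidazole | COc1ccc(Oc2cccc(Cc3nccn3C(c3ccccc3)(c3ccccc3)c3ccccc3)c2)c(Cc2nccn2C(c2ccccc2)(c2ccccc2)c2ccccc2)c1 | intermediate
9 | Lepidine C, 2-[[2-[3-(1H-imidazol-2-ylmethyl)phenoxy]-5-methoxyphenyl]methyl]-1H-imidazole | COc1ccc(Oc2cccc(Cc3ncc[nH]3)c2)c(Cc2ncc[nH]2)c1 | target

Total step count: 4. Longest linear sequence: 3 steps (1 → 3 → 8 → 9, or 4 → 5 → 8 → 9).

Steps most likely to fail

Step 3. Metalation of 5 may go partly to ring carbon C5 instead of the methyl group. Transmetalation of the bulky zinc reagent may be slow, so that the second C–Br bond, ortho to the aryloxy group, is reduced instead of coupled. Some coupling may occur at N3. The fallback reverses the polarity of the C–C bond formation and sets out from 3. Twofold bromine–lithium exchange (n-BuLi, THF, −78 °C) and trapping with DMF should give 2-(3-formylphenoxy)-5-methoxybenzaldehyde F1. (1-Tritylimidazol-2-yl)lithium F2, made from commercial 1-tritylimidazole and n-BuLi in THF, should add to both formyl groups to give the bis-carbinol [2-[3-[hydroxy(1-tritylimidazol-2-yl)methyl]phenoxy]-5-methoxyphenyl](1-tritylimidazol-2-yl)methanol F3. Its two carbinol centres would form unselectively, which is of no consequence because both are removed. Hydrogenolysis (H2, Pd/C, AcOH, aq. HCl, 60 °C) should then remove both benzylic hydroxyl groups and both trityl groups, and the sequence comes back to the route at the target 9.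

Step 1. O-Arylation of the ortho-brominated phenol may be slow, while the boronic acid is lost by protodeboronation and oxidative homocoupling and the electron-rich phenol is oxidised by divalent copper. The fallback uses no metal and sets out from 1. (3-Bromophenyl)(2,4,6-trimethoxyphenyl)iodonium tosylate F4 would be prepared from 1-bromo-3-iodobenzene with mCPBA and TsOH·H2O, then 1,3,5-trimethoxybenzene. With 1 and K2CO3 in THF at rt to 50 °C, ligand coupling on trivalent iodine should transfer the less electron-rich 3-bromophenyl group to the phenoxide oxygen. The sequence comes back to the route at 3.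

Step 4. The trityl cation may return to a ring nitrogen or alkylate the electron-rich ring A if it is not trapped fast enough, and the polar, basic product may be lost during aqueous work-up. The fallback changes the protecting-group strategy to one cleaved without a carbocation and sets out from 3. Commercial 1-benzyl-2-methylimidazole would be metalated at the methyl group (n-BuLi, THF, −78 °C) to [(1-benzylimidazol-2-yl)methyl]lithium F5 and transmetalated with ZnCl2 to chloro[(1-benzylimidazol-2-yl)methyl]zinc F6. Twofold coupling with 3 under the conditions of step 3 should give 1-benzyl-2-[[2-[3-[(1-benzylimidazol-2-yl)methyl]phenoxy]-5-methoxyphenyl]methyl]imidazole F7. Hydrogenolysis (H2, Pd(OH)2/C, AcOH, MeOH, 50 °C) should remove both N-benzyl groups, and the sequence comes back to the route at 9.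

Further compounds
F1 | step 3 | 2-(3-formylphenoxy)-5-methoxybenzaldehyde | COc1ccc(Oc2cccc(C=O)c2)c(C=O)c1
F2 | step 3 | (1-tritylimidazol-2-yl)lithium | [Li]c1nccn1C(c1ccccc1)(c1ccccc1)c1ccccc1
F3 | step 3 | [2-[3-[hydroxy(1-tritylimidazol-2-yl)methyl]phenoxy]-5-methoxyphenyl](1-tritylimidazol-2-yl)methanol (mixture of diastereomers) | COc1ccc(Oc2cccc(C(O)c3nccn3C(c3ccccc3)(c3ccccc3)c3ccccc3)c2)c(C(O)c2nccn2C(c2ccccc2)(c2ccccc2)c2ccccc2)c1
F4 | step 1 | (3-bromophenyl)(2,4,6-trimethoxyphenyl)iodonium tosylate | COc1cc(OC)c([I+]c2cccc(Br)c2)c(OC)c1.Cc1ccc(cc1)S(=O)(=O)[O-]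
F5 | step 4 | [(1-benzylimidazol-2-yl)methyl]lithium | [Li]Cc1nccn1Cc1ccccc1
F6 | step 4 | chloro[(1-benzylimidazol-2-yl)methyl]zinc | Cl[Zn]Cc1nccn1Cc1ccccc1
F7 | step 4 | 1-benzyl-2-[[2-[3-[(1-benzylimidazol-2-yl)methyl]phenoxy]-5-methoxyphenyl]methyl]imidazole | COc1ccc(Oc2cccc(Cc3nccn3Cc3ccccc3)c2)c(Cc2nccn2Cc2ccccc2)c1
A1 | direct plan | methyl 2-(2-bromo-5-methoxyphenyl)acetate | COC(=O)Cc1cc(OC)ccc1Br
A2 | direct plan | methyl 2-(3-hydroxyphenyl)acetate | COC(=O)Cc1cccc(O)c1
A3 | direct plan | methyl 2-[5-methoxy-2-[3-(2-methoxy-2-oxoethyl)phenoxy]phenyl]acetate | COC(=O)Cc1cccc(Oc2ccc(OC)cc2CC(=O)OC)c1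
A4 | direct plan | 2-[3-[2-(2-hydroxyethyl)-4-methoxyphenoxy]phenyl]ethanol | COc1ccc(Oc2cccc(CCO)c2)c(CCO)c1
A5 | direct plan | 2-[5-methoxy-2-[3-(2-oxoethyl)phenoxy]phenyl]acetaldehyde | COc1ccc(Oc2cccc(CC=O)c2)c(CC=O)c1
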